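I was asked for a reading at 12 d, which looked like a question of rates, so I first checked whether the clock still mattered in the earlier runs.

| setting | midnight | dusk | flask |
|---|---|---|---|
| starting material | 0.50 M (fed, over 25 min) | 0.50 M (fed, over 25 min) | 0.50 M (fed, over 25 min) |
| coupling partner | 0.30 M | 0.45 M | 0.600 M |
| remark | run made earlier; the fed solution adds 0.10 times the starting volume | run made earlier; the fed solution adds 0.10 times the starting volume | the fed solution adds 0.10 times the starting volume |
| time |  |  | 12 d |

- midnight (time / d: starting material / %, single product / %): 0.833: 57.5, 27.3; 2.50: 56.7, 28.2; 4.00: 57.1, 27.3; 6.00: 57.8, 27.2; 10.0: 56.8, 28.1
- dusk (time / d: starting material / %, single product / %): 0.833: 41.6, 30.4; 2.50: 42.7, 30.3; 4.00: 41.6, 29.5; 6.00: 42.0, 29.8; 10.0: 42.5, 29.7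

(scatter of a reading: 0.5 percentage points)

- how much of the starting material has reacted by 12 d
- how much single product there is at 12 d, in percent of the starting material charged
- how much over-reaction product there is at 12 d, in percent of the starting material charged

- charges are per starting volume, the dose included; the dosed solution carries all of it
- the numbers in the tables scatter with a standard deviation of 0.5 percentage points
- steps that have been proposed: starting material + coupling partner -> single product; coupling partner + single product -> double product; coupling partner + double product -> tris adduct; coupling partner + single product -> over-reaction product

The midnight run read 57.5% of starting material at 0.833 d and 56.8% at 10.0 d, a difference of 0.7 percentage points against a scatter of 0.5 points. So I took it as stopped with starting material unused, with the coupling partner as limiting reagent, and I counted instead of integrating.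

The midnight run gave 1.40 of coupling partner charged per starting material reacted, and I called this the spend. The dusk run gave 1.55. Single product costs one partner, double and over-reaction product two, tris adduct three, so a rising spend means more later product.

The partner charges rise by equal steps across the midnight run, the dusk run and the flask, so I carried the spend on by the same step to 1.71. With 1.20 equivalents, the flask should then stop at 70.3% conversion. Double product and over-reaction product stand at the same count, and I drew no split between them from the spend.

The forecast gave 69.7% conversion, a little below mine, with 27.2% single product and 20% over-reaction product, noting that “the split is poorly determined”.

The flask gave 69.3% conversion, 27.7% single product and 27.1% over-reaction product.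

    starting material + coupling partner → single product (k = 8.50 × 10⁻⁴ L mol⁻¹ s⁻¹)
    coupling partner + single product → double product (k = 4.30 × 10⁻⁴ L mol⁻¹ s⁻¹)
    coupling partner + double product → tris adduct (k = 0.00200 L mol⁻¹ s⁻¹)
    coupling partner + single product → over-reaction product (k = 8.00 × 10⁻⁴ L mol⁻¹ s⁻¹)

At 12.0 d the flask held 0% of its charged coupling partner, and its spend came to 1.73. A neighbour flask, the same but charged with 0.36 M of coupling partner, lies between the midnight and dusk runs, and between them I interpolated the spend to 1.46. That predicts 49.2% conversion, and the neighbour flask gave 49.2%.

All runs stem from a simulated flask for substances that don't exist; the scatter is artificial.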